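## Structural features

The target is a C25 terpenoid made of a cis-fused decalin (ring A: C1–C5 and C10; ring B: C5–C10, labdane-type numbering) and an unsaturated side chain on C9. Ring A carries only hydrocarbon substituents, the gem-dimethyl C4 and the angular methyl on C10. The only two stereocentres, C5 (R) and the quaternary C10 (S), are adjacent, sit next to the quaternary C4, and place H-5 and the C10 methyl on the same face. Ring B holds a tetrasubstituted C8=C9 alkene with a methyl on C8. From C9 a two-carbon link (C11–C12) leads to a trisubstituted (E)-C13=C14 alkene with a hydroxymethyl group on C13, conjugated through an (E)-C15=C16 alkene to C4 of a furan-2(5H)-one. This trienyl butenolide with its allylic alcohol is the fragile part (base, hydride and dissolving-metal reagents, acid, light), so it has to be completed last. The real difficulty is the cis ring fusion at a quaternary carbon, as a single enantiomer, in a ring without any heteroatom handle. The key step exploits two facts: C10 with its methyl can be the β-carbon of an isophorone-like enone in ring A (C2 carbonyl, C1=C10), and C9 can be an aldehyde carbon on a four-carbon chain hanging from the neighbouring C5. Both carbons are electrophilic, and a one-electron reduction joins them as C9–C10 on the face fixed by C5.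

## Logic of the disconnections

47 is first cut between C16 and the ring carbon of the lactone, giving 43 and 46. This takes away the one group that would not survive hydride, base or organometallic steps and leaves a tin-bearing dienol. The forward coupling must keep both alkene geometries and tolerate a free allylic alcohol. 46 goes back in one step to 44 and 45.

43 is traced to 41 by a change of oxidation level at the C13 substituent, and 41 is cut across C13=C14 into 35 and 39. The cut falls on the only trisubstituted alkene of the chain and turns its geometry into a matter of a thermodynamically controlled olefination. The forward step must give the E isomer and leave the C–Sn bond alone, and the reduction that follows must be 1,2-selective. 39 goes back through 38 to 36 and 37.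

35 is cut at C12–C13 into 32 and 33, and 32 goes back through 30 to 27 by exchange of iodine for oxygen and removal of the C12 oxygen. The whole chain is thereby reduced to a vinyl group on C9. The forward steps need a borane that tells a monosubstituted from a tetrasubstituted alkene and a carbanion that substitutes and does not eliminate.

27 is cut at C9–C11 into 25 and 26, 25 is traced to 22, and 22 is cut at C8–C17 into 19 and 20. All substituents of the C8=C9 alkene then derive from a single carbonyl at C9, and the regiochemistry is unambiguous because C10 is quaternary. The demand is coupling at a hindered, tetrasubstituted alkenyl triflate.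

19 is traced through 18 to 16 by adjusting the oxidation level at C9 and restoring a carbonyl at C2. This exposes a C9 carbinol and a C2 ketone in a 1,4-relationship across C10. The forward deoxygenation must spare the carbinol and must not touch the ring fusion.

16 is cut at C9–C10, which opens ring B and gives 13. One ring, the quaternary centre and the carbinol centre disappear, and C5 remains as the only stereocentre. The forward step must join two electrophilic carbons, close the ring 6-exo, and do so on the face of C10 that lies on the side of the C5 chain.

13 is cut at C8–C9 into 11 and 12, a one-carbon extension of a terminal alkene; the forward step must be linear-selective and leave the enone alone.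

11 is cut at the C10–methyl bond into 7 and 8 (with 9 for the carbonyl oxygen), with a 1,3-shift of the carbonyl. The forward addition must be 1,2 and must not enolise the neighbouring stereocentre.

7 is traced to 6, and 6 is cut into 3 and 4; the bond in question is C5–C6, and its formation creates the only stereocentre that has to be made by asymmetric catalysis. The demand is face selection at a tertiary enolate carbon without equilibration.

3 is cut at its enol ether C–O bond into 1 and 2.

## Other disconnections considered

Alternative 1: The cut is the C1–C10 bond of ring A, paid for with a sacrificial C3–C8 bond. Bridged vinyl carbinol A1 would be reached by dearomatisation of a phenol, cycloaddition with a two-carbon dienophile and vinyl addition to the C3 carbonyl. Its potassium alkoxide (KH, 18-crown-6) would rearrange by an anionic oxy-Cope [3,3] shift to cis-decalin A2.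
- In its favour: the boat-shaped transition state inside the bicycle can only give the cis fusion. A2 already holds the C8=C9 alkene, the C8 methyl and an oxygenated C11–C12 arm on C9, so steps 9 to 12 of the chosen plan would not be needed. On this point the alternative is the better plan.
- Against it here: the absolute configuration would have to come from the cycloaddition of an achiral, fully substituted dienone with a simple dienophile, for which no dependable catalytic asymmetric version can be assumed, so a resolution is likely. The vinyl nucleophile must add to a carbonyl flanked by the quaternary C4 and the methylated bridgehead C8, and from the face over the substituted C9=C10 bridge. The penta-substituted aromatic precursor is a multistep target in itself.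
- Comparison: removal of the C3 carbonyl of A2 is of the same kind and difficulty as step 7 (equal). Both key steps are stereospecific by geometry (equal). The chosen plan is ahead in its source of absolute configuration and in unhindered early steps. Total step counts should be similar once the aromatic precursor and a resolution are counted.

Alternative 2: The cuts are C4–C5 and C9–C10, which open both rings to the acyclic (Z)-dienyl β-keto ester A3. A chiral Brønsted acid assisted by a Lewis acid (a BINOL-type diol with SnCl4) would protonate the terminal C3=C4 alkene. The Z-alkene C5=C10 would then add to C4, and the enol of the keto ester would close ring B at C10 to give A4.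
- In its favour: two rings, two C–C bonds and both stereocentres would form in one step from a precursor very close to commercial materials. In step economy up to the decalin this is clearly the better plan. A4 has oxygen on C8 (for the methyl, via an enol triflate) and a carbon, C11, on C9, which is equal to or better than what 16 offers.
- Against it here: the cis fusion depends on a fully concerted anti addition across the Z-alkene. Any lifetime of the tertiary C10 cation opens the way to the trans isomer, and the Z-alkene forces an axial substituent in the chair-like transition state, which slows the concerted path. Enantioselective protonation has to compete with binding of SnCl4 to the β-keto ester. C11 is one carbon short of the C11–C12 link, so a homologation remains.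
- Comparison: the chosen plan is mechanistically safer, because its relative configuration follows from a short tether and its absolute configuration from a separate allylation. In the alternative both rest on one cationic event of unfavourable geometry. The alternative would be shorter by several steps if that event were selective.

Alternative 3: The cuts are C1–C10 and C4–C5 of ring A. Quinone A5 and diene A6 would combine in a Diels–Alder reaction under a chiral oxazaborolidinium Lewis acid to give the cis-fused adduct A7.
- In its favour: the suprafacial cycloaddition guarantees the cis fusion and would set C5 and C10 in one catalytic enantioselective step from two cheap compounds. In convergence and in steps to the bicycle this is better than the chosen plan. The C8 methyl is in place and C9 is a carbonyl. Catalyst binding at the less hindered C6 carbonyl should direct the unsubstituted diene terminus to the methylated quinone carbon, which is the regiochemistry needed.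
- Against it here: A6 is a reluctant diene, because the Z-methyl on its substituted terminus disfavours the s-cis conformer, and it is prone to acid-induced isomerisation. Its fully substituted terminus must form the congested C4–C5 bond. A7 carries more functionality than needed: the C6 carbonyl and the C2=C3 alkene must go, and C7=C8 must be moved to C8=C9 while a chain is attached at the hindered C9. H-5 stays α to the C6 carbonyl, so acid or base may epimerise it towards the trans isomer.
- Comparison: both plans take the absolute configuration from asymmetric catalysis (equal). The alternative is better in convergence and in bringing the C8 methyl. The chosen plan is better in redox economy after the key step and in the configurational safety of C5, which is never next to a carbonyl once ring B is closed. The total step count of the alternative is expected to be comparable or higher.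

Key step: step 6

Conventions and assumption:
- Labdane-type numbering is used for the decalin and the chain.
- "Dec" stands for (4aR,8aS)-2,5,5,8a-tetramethyl-3,4,4a,5,6,7,8,8a-octahydronaphthalen-1-yl, the cis-fused bicycle attached through C9 with H-5 and the C10 methyl on the same face.
- The structures of 13, 16 and 47 were cross-checked atom by atom: 13 is R, 16 is 4aR,8S,8aS, and both carry the C5 and C10 configurations of 47 (5R,10S). No correction was needed.
- Assumption: the sense of induction of the diphosphine in step 3 is assigned by analogy with related cyclic enol carbonates. If it proves opposite, the equally available antipode of the ligand is used.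
- The ANDEN-phenyl diphosphine is N,N'-(9,10-dihydro-9,10-ethanoanthracene-11,12-diyl)bis[2-(diphenylphosphanyl)benzamide].

## Steps

Step 1
Reactants: 1 dimedone (5,5-dimethylcyclohexane-1,3-dione); 2 2-methylpropan-1-ol
Product: 3 3-isobutoxy-5,5-dimethylcyclohex-2-en-1-one
Conditions: i-BuOH, TsOH·H2O (cat.), toluene, reflux, Dean–Stark trap
Reagents that add atoms: 2-methylpropan-1-ol, CC(C)CO
Why: Acid-catalysed enol etherification of a symmetrical cyclic 1,3-dione (vinylogous ester formation) is driven by azeotropic removal of water and can give only one regioisomer.

Step 2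
Reactants: 3 3-isobutoxy-5,5-dimethylcyclohex-2-en-1-one; 4 allyl chloroformate
Product: 6 allyl 5-isobutoxy-3,3-dimethylcyclohexa-1,5-dien-1-yl carbonate, via lithium dienolate 5 (not isolated)
Conditions: LiN(i-Pr)2, THF, −78 °C; TMEDA; ClCO2CH2CH=CH2, −78 → 0 °C
Reagents that add atoms: allyl chloroformate, C=CCOC(=O)Cl
Why: Kinetic α′-deprotonation of the vinylogous ester gives the cross-conjugated dienolate, which the hard chloroformate acylates on oxygen (enol carbonate formation). Any C-acylated β-keto ester formed alongside would enter step 3 through the same palladium enolate.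

Step 3
Reactants: 6 allyl 5-isobutoxy-3,3-dimethylcyclohexa-1,5-dien-1-yl carbonate
Product: 7 (R)-6-allyl-3-isobutoxy-5,5-dimethylcyclohex-2-en-1-one
Conditions: Pd2(dba)3·CHCl3 (2.5 mol%), (S,S)-ANDEN-phenyl diphosphine (5.5 mol%), 1,4-dioxane, 23 °C
Reagents that add atoms: none
Why: Decarboxylative asymmetric allylic alkylation (Tsuji–Trost type): zerovalent palladium ionises the allyl carbonate, CO2 is lost, and the enolate recombines with the π-allyl cation inside the chiral pocket, which selects one face of the enolate carbon and sets the R centre (future C5). The base-free conditions keep the enolate from equilibrating, so the tertiary centre should be neither racemised nor allylated twice.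

Step 4
Reactants: 7 (R)-6-allyl-3-isobutoxy-5,5-dimethylcyclohex-2-en-1-one; 8 methyllithium; 9 water
Product: 11 (R)-4-allyl-3,5,5-trimethylcyclohex-2-en-1-one, via lithium carbinolate 10 (not isolated)
Conditions: MeLi, CeCl3, THF, −78 °C; then 1 M HCl (aq), 0 °C → rt
Reagents that add atoms: methyllithium, [Li]C; water, O
Why: 1,2-Addition of the organocerium reagent to the vinylogous ester carbonyl, then acid-induced ionisation of the tertiary allylic carbinol and hydrolysis of the oxocarbenium ion (Stork–Danheiser transposition), moves the carbonyl to the former enol ether carbon and brings in the future C10 methyl. The low basicity of the cerium reagent and the mild acid leave the stereocentre, now γ to the carbonyl, untouched.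

Step 5
Reactants: 11 (R)-4-allyl-3,5,5-trimethylcyclohex-2-en-1-one; 12 carbon monoxide
Product: 13 (R)-4-(4-oxobutyl)-3,5,5-trimethylcyclohex-2-en-1-one
Conditions: Rh(acac)(CO)2 (1 mol%), BiPhePhos (2 mol%), CO/H2 (1:1, 10 bar), toluene, 60 °C
Reagents that add atoms: carbon monoxide, [C-]#[O+]
Why: Rhodium-catalysed hydroformylation with a wide-bite-angle bisphosphite is selective for the linear aldehyde of a monosubstituted alkene and adds the C9 carbon. The trisubstituted, conjugated ring alkene does not react under these mild conditions.

Step 6
Reactants: 13 (R)-4-(4-oxobutyl)-3,5,5-trimethylcyclohex-2-en-1-one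
Product: 16 (4aR,8S,8aS)-8-hydroxy-4,4,8a-trimethyloctahydronaphthalen-2(1H)-one (cis-fused; C9 hydroxyl on the side of the C10 methyl), via samarium ketyl 14 (not isolated), via samarium enolate 15 (not isolated)
Conditions: SmI2 (2.5 equiv), t-BuOH (2 equiv), THF, −78 → 0 °C, slow addition of 13 to the reagent; aq NH4Cl
Reagents that add atoms: none
Why: SmI2 (divalent samarium) transfers one electron to the aldehyde to give ketyl 14, a nucleophilic α-oxy radical that adds to the electron-poor enone β-carbon C10; a second electron turns the resulting α-keto radical into enolate 15 of trivalent samarium, which t-BuOH and the work-up protonate to the C2 ketone. The closest known reaction type is the SmI2 ketyl–olefin (aldehyde–enone) reductive cyclisation. Ring B closes in the 6-exo-trig mode, the attacked C1=C10 bond lying outside the new ring. C10 is controlled by the existing C5 centre: the four-carbon tether prefers the pseudoaxial position (allylic strain with the C10 methyl) and can reach the π-face of C10 only on its own side, so the new C9–C10 bond is cis to C5–C6 and the methyl ends cis to H-5. C9 is set by the chair-like transition state in which the bulky, solvated samarium alkoxide turns away from the enone, which places the hydroxyl on the side of the methyl; this centre is cleared in step 8, so its control is not needed. The step needs chemoselectivity for cyclisation over pinacol coupling and over simple reduction of either carbonyl, which the intramolecular 6-exo trap, inverse addition at low concentration and the weak proton donor should provide, and it needs the cis fusion, which the short tether from C5 secures.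

Step 7
Reactants: 16 (4aR,8S,8aS)-8-hydroxy-4,4,8a-trimethyloctahydronaphthalen-2(1H)-one
Product: 18 (1S,4aR,8aS)-5,5,8a-trimethyldecahydronaphthalen-1-ol, via hydrazone 17 (not isolated)
Conditions: N2H4·H2O, KOH, diethylene glycol, 130 °C, then 200 °C with removal of water
Reagents that add atoms: none
Why: Wolff–Kishner reduction (Huang-Minlon procedure): the C2 carbonyl, flanked by two methylene groups, forms the hydrazone, which loses N2 under hot KOH to leave a methylene group. The carbinol is inert as its alkoxide and neither ring-fusion centre is α to the carbonyl, so the cis fusion cannot be lost.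

Step 8
Reactants: 18 (1S,4aR,8aS)-5,5,8a-trimethyldecahydronaphthalen-1-ol
Product: 19 (4aR,8aS)-5,5,8a-trimethyloctahydronaphthalen-1(2H)-one
Conditions: Dess–Martin periodinane, CH2Cl2, 0 °C → rt
Reagents that add atoms: none
Why: Dess–Martin oxidation of a hindered secondary alcohol to the ketone under neutral conditions. Both C9 epimers would converge here, and the quaternary C10 rules out epimerisation of the ring fusion.

Step 9
Reactants: 19 (4aR,8aS)-5,5,8a-trimethyloctahydronaphthalen-1(2H)-one; 20 iodomethane
Product: 22 (4aR,8aS)-2,5,5,8a-tetramethyloctahydronaphthalen-1(2H)-one (mixture of epimers at the methylated carbon C8), via lithium enolate 21 (not isolated)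
Conditions: LiN(i-Pr)2, THF, −78 °C; MeI, −78 → 0 °C
Reagents that add atoms: iodomethane, CI
Why: Alkylation of a regiodefined lithium enolate: only C8 carries α-hydrogens, so methylation can occur only there. The new C8 centre is of no consequence because it becomes trigonal in step 10.

Step 10
Reactants: 22 (4aR,8aS)-2,5,5,8a-tetramethyloctahydronaphthalen-1(2H)-one; 23 N-phenylbis(trifluoromethanesulfonimide)
Product: 25 Dec trifluoromethanesulfonate (enol triflate on C9, alkene C8=C9), via lithium enolate 24 (not isolated)
Conditions: LiN(i-Pr)2, THF, −78 → 0 °C; PhNTf2, 0 °C → rt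
Reagents that add atoms: N-phenylbis(trifluoromethanesulfonimide), O=S(=O)(N(c1ccccc1)S(=O)(=O)C(F)(F)F)C(F)(F)F
Why: Enol triflate formation by O-sulfonylation of the only possible enolate (towards C8) gives the tetrasubstituted C8=C9 alkenyl triflate. The same operation is routine for 2,2,6-trimethylcyclohexanone, the monocyclic counterpart of 22.

Step 11
Reactants: 25 Dec trifluoromethanesulfonate; 26 tributyl(vinyl)stannane
Product: 27 (4aR,8aS)-1-ethenyl-2,5,5,8a-tetramethyl-3,4,4a,5,6,7,8,8a-octahydronaphthalene (Dec–CH=CH2)
Conditions: Pd(PPh3)4 (5 mol%), LiCl (3 equiv), THF, 65 °C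
Reagents that add atoms: tributyl(vinyl)stannane, C=C[Sn](CCCC)(CCCC)CCCC
Why: Stille coupling of an alkenyl triflate with a vinylstannane in the presence of LiCl forms C9–C11 without moving the ring alkene. Vinyl is the smallest sp2 partner and couples even with hindered cyclohexenyl triflates.

Step 12
Reactants: 27 Dec–CH=CH2; 28 hydrogen peroxide
Product: 30 2-Dec-ethan-1-ol, via B-alkyl-9-BBN 29 (not isolated)
Conditions: 9-BBN, THF, 0 °C → rt; then 3 M NaOH, 30% H2O2, 0 °C → rt
Reagents that add atoms: hydrogen peroxide, OO
Why: Hydroboration–oxidation: the bulky 9-BBN adds boron to the terminal carbon of the monosubstituted alkene only and leaves the tetrasubstituted ring alkene alone. Alkaline peroxide then replaces boron by hydroxyl at C12.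

Step 13
Reactants: 30 2-Dec-ethan-1-ol; 31 iodine
Product: 32 1-iodo-2-Dec-ethane
Conditions: I2, PPh3, imidazole, CH2Cl2, 0 °C → rt
Reagents that add atoms: iodine, II
Why: Appel iodination: the primary alcohol is activated as its alkoxyphosphonium ion and displaced by iodide (SN2). The neutral conditions spare the tetrasubstituted alkene.

Step 14
Reactants: 32 1-iodo-2-Dec-ethane; 33 triethyl phosphonoacetate
Product: 35 ethyl 4-Dec-2-(diethoxyphosphoryl)butanoate (both epimers at C13), via sodium phosphonoacetate 34 (not isolated)
Conditions: NaH, (EtO)2P(O)CH2CO2Et (2 equiv), DMF, 0 °C → rt; then 32, 60 °C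
Reagents that add atoms: triethyl phosphonoacetate, CCOC(=O)CP(=O)(OCC)OCC
Why: SN2 C-alkylation of the soft, stabilised phosphonoacetate carbanion by a primary iodide forms C12–C13. An excess of the carbanion limits dialkylation and its low basicity disfavours elimination back to 27; the new stereocentre is removed in step 17.

Step 15
Reactants: 36 prop-2-yn-1-ol; 37 tributyltin hydride
Product: 38 (E)-3-(tributylstannyl)prop-2-en-1-ol
Conditions: Bu3SnH, AIBN (cat.), neat, 80 °C; chromatography
Reagents that add atoms: tributyltin hydride, CCCC[SnH](CCCC)CCCC
Why: Radical hydrostannation of a terminal alkyne: reversible addition of the stannyl radical funnels the adducts to the more stable E-β-stannyl alkene, which is separated from minor isomers.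

Step 16
Reactants: 38 (E)-3-(tributylstannyl)prop-2-en-1-ol
Product: 39 (E)-3-(tributylstannyl)prop-2-enal
Conditions: MnO2, CH2Cl2, rt
Reagents that add atoms: none
Why: Oxidation of an allylic alcohol with activated MnO2 stops at the aldehyde and preserves the C–Sn bond and the E geometry.

Step 17
Reactants: 35 ethyl 4-Dec-2-(diethoxyphosphoryl)butanoate; 39 (E)-3-(tributylstannyl)prop-2-enal
Product: 41 ethyl (2E,4E)-2-(2-Dec-ethyl)-5-(tributylstannyl)penta-2,4-dienoate, via sodium phosphonate carbanion 40 (not isolated)
Conditions: NaH, THF, 0 °C; then 39, 0 °C → rt
Reagents that add atoms: (E)-3-(tributylstannyl)prop-2-enal, O=C/C=C/[Sn](CCCC)(CCCC)CCCC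
Why: Horner–Wadsworth–Emmons olefination: the adducts of the stabilised carbanion and the enal equilibrate, and elimination through the less crowded oxaphosphetane places the ester trans to the dienyl carbon, giving (E)-C13=C14. The (E)-alkenylstannane of 39 is carried through unchanged.

Step 18
Reactants: 41 ethyl (2E,4E)-2-(2-Dec-ethyl)-5-(tributylstannyl)penta-2,4-dienoate
Product: 43 (2E,4E)-2-(2-Dec-ethyl)-5-(tributylstannyl)penta-2,4-dien-1-ol, via dienal 42 (not isolated)
Conditions: i-Bu2AlH (2.5 equiv), CH2Cl2, −78 → −20 °C; aq KNaC4H4O6
Reagents that add atoms: none
Why: 1,2-Reduction of an α,β-unsaturated ester by an electrophilic aluminium hydride gives the allylic alcohol without conjugate reduction. Alkenes and the alkenylstannane do not react with i-Bu2AlH at low temperature.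

Step 19
Reactants: 44 tetronic acid (furan-2,4(3H,5H)-dione); 45 trifluoromethanesulfonic anhydride
Product: 46 5-oxo-2,5-dihydrofuran-3-yl trifluoromethanesulfonate
Conditions: Tf2O, i-Pr2NEt, CH2Cl2, −78 °C
Reagents that add atoms: trifluoromethanesulfonic anhydride, O=S(=O)(OS(=O)(=O)C(F)(F)F)C(F)(F)F
Why: O-Sulfonylation of the enol form of a cyclic β-keto lactone gives the vinylogous acyl triflate. Low temperature and a hindered amine limit decomposition of the product.

Step 20
Reactants: 43 (2E,4E)-2-(2-Dec-ethyl)-5-(tributylstannyl)penta-2,4-dien-1-ol; 46 5-oxo-2,5-dihydrofuran-3-yl trifluoromethanesulfonate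
Product: 47 4-[(1E,3E)-6-Dec-4-(hydroxymethyl)hexa-1,3-dien-1-yl]furan-2(5H)-one (CNP0232848.3)
Conditions: Pd2(dba)3 (2.5 mol%), AsPh3 (20 mol%), LiCl (3 equiv), NMP, rt, exclusion of light
Reagents that add atoms: 5-oxo-2,5-dihydrofuran-3-yl trifluoromethanesulfonate, O=C1C=C(OS(=O)(=O)C(F)(F)F)CO1
Why: Stille coupling: oxidative addition of zerovalent palladium to the electron-poor triflate is fast, and transmetalation and reductive elimination proceed with retention at both sp2 carbons, so the (E,E)-diene is preserved. The neutral, room-temperature conditions tolerate the free allylic alcohol and the butenolide, which is why this bond is made last.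

## Compound list

1 | dimedone (5,5-dimethylcyclohexane-1,3-dione) | CC1(C)CC(=O)CC(=O)C1 | starting material
2 | 2-methylpropan-1-ol | CC(C)CO | starting material
3 | 3-isobutoxy-5,5-dimethylcyclohex-2-en-1-one | CC(C)COC1=CC(=O)CC(C)(C)C1 | intermediate
4 | allyl chloroformate | C=CCOC(=O)Cl | starting material
5 | lithium 5-isobutoxy-3,3-dimethylcyclohexa-1,5-dien-1-olate | [Li+].[O-]C1=CC(C)(C)CC(OCC(C)C)=C1 | intermediate (not isolated)
6 | allyl 5-isobutoxy-3,3-dimethylcyclohexa-1,5-dien-1-yl carbonate | C=CCOC(=O)OC1=CC(C)(C)CC(OCC(C)C)=C1 | intermediate
7 | (R)-6-allyl-3-isobutoxy-5,5-dimethylcyclohex-2-en-1-one | C=CC[C@H]1C(=O)C=C(OCC(C)C)CC1(C)C | intermediate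
8 | methyllithium | [Li]C | starting material
9 | water | O | starting material
10 | lithium (6R)-6-allyl-3-isobutoxy-1,5,5-trimethylcyclohex-2-en-1-olate (both C1 epimers) | C=CC[C@H]1C(C)([O-])C=C(OCC(C)C)CC1(C)C.[Li+] | intermediate (not isolated)
11 | (R)-4-allyl-3,5,5-trimethylcyclohex-2-en-1-one | C=CC[C@H]1C(C)=CC(=O)CC1(C)C | intermediate
12 | carbon monoxide | [C-]#[O+] | starting material
13 | (R)-4-(4-oxobutyl)-3,5,5-trimethylcyclohex-2-en-1-one | O=CCCC[C@H]1C(C)=CC(=O)CC1(C)C | intermediate
14 | samarium ketyl of 13 (C9 radical, O–SmI2) | I[Sm](I)O[CH]CCC[C@H]1C(C)=CC(=O)CC1(C)C | intermediate (not isolated)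
15 | samarium enolate–alkoxide of 16 (C1=C2 enolate, C9 alkoxide) | I[Sm](I)O[C@H]1CCC[C@@H]2C(C)(C)CC(O[Sm](I)I)=C[C@]12C | intermediate (not isolated)
16 | (4aR,8S,8aS)-8-hydroxy-4,4,8a-trimethyloctahydronaphthalen-2(1H)-one | O[C@H]1CCC[C@@H]2C(C)(C)CC(=O)C[C@]12C | intermediate
17 | hydrazone of 16 at C2 | O[C@H]1CCC[C@@H]2C(C)(C)CC(=NN)C[C@]12C | intermediate (not isolated)
18 | (1S,4aR,8aS)-5,5,8a-trimethyldecahydronaphthalen-1-ol | O[C@H]1CCC[C@@H]2C(C)(C)CCC[C@]12C | intermediate
19 | (4aR,8aS)-5,5,8a-trimethyloctahydronaphthalen-1(2H)-one | O=C1CCC[C@@H]2C(C)(C)CCC[C@]12C | intermediate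
20 | iodomethane | CI | starting material
21 | lithium enolate of 19 (C8=C9) | [Li+].[O-]C1=CCC[C@@H]2C(C)(C)CCC[C@]12C | intermediate (not isolated)
22 | (4aR,8aS)-2,5,5,8a-tetramethyloctahydronaphthalen-1(2H)-one (C8 epimers) | O=C1C(C)CC[C@@H]2C(C)(C)CCC[C@]12C | intermediate
23 | N-phenylbis(trifluoromethanesulfonimide) | O=S(=O)(N(c1ccccc1)S(=O)(=O)C(F)(F)F)C(F)(F)F | starting material
24 | lithium enolate of 22 (C8=C9) | [Li+].[O-]C1=C(C)CC[C@@H]2C(C)(C)CCC[C@]12C | intermediate (not isolated)
25 | (4aR,8aS)-2,5,5,8a-tetramethyl-3,4,4a,5,6,7,8,8a-octahydronaphthalen-1-yl trifluoromethanesulfonate | CC1=C(OS(=O)(=O)C(F)(F)F)[C@@]2(C)CCCC(C)(C)[C@H]2CC1 | intermediate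
26 | tributyl(vinyl)stannane | C=C[Sn](CCCC)(CCCC)CCCC | starting material
27 | (4aR,8aS)-1-ethenyl-2,5,5,8a-tetramethyl-3,4,4a,5,6,7,8,8a-octahydronaphthalene | CC1=C(C=C)[C@@]2(C)CCCC(C)(C)[C@H]2CC1 | intermediate
28 | hydrogen peroxide | OO | starting material
29 | 9-(2-Dec-ethyl)-9-borabicyclo[3.3.1]nonane | CC1=C(CCB3C4CCCC3CCC4)[C@@]2(C)CCCC(C)(C)[C@H]2CC1 | intermediate (not isolated)
30 | 2-Dec-ethan-1-ol | CC1=C(CCO)[C@@]2(C)CCCC(C)(C)[C@H]2CC1 | intermediate
31 | iodine | II | starting material
32 | 1-iodo-2-Dec-ethane | CC1=C(CCI)[C@@]2(C)CCCC(C)(C)[C@H]2CC1 | intermediate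
33 | triethyl phosphonoacetate | CCOC(=O)CP(=O)(OCC)OCC | starting material
34 | sodium salt of triethyl phosphonoacetate | [Na+].CCOC(=O)[CH-]P(=O)(OCC)OCC | intermediate (not isolated)
35 | ethyl 4-Dec-2-(diethoxyphosphoryl)butanoate (C13 epimers) | CC1=C(CCC(C(=O)OCC)P(=O)(OCC)OCC)[C@@]2(C)CCCC(C)(C)[C@H]2CC1 | intermediate
36 | prop-2-yn-1-ol | C#CCO | starting material
37 | tributyltin hydride | CCCC[SnH](CCCC)CCCC | starting material
38 | (E)-3-(tributylstannyl)prop-2-en-1-ol | OC/C=C/[Sn](CCCC)(CCCC)CCCC | intermediate
39 | (E)-3-(tributylstannyl)prop-2-enal | O=C/C=C/[Sn](CCCC)(CCCC)CCCC | intermediate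
40 | sodium carbanion of 35 | [Na+].CC1=C(CC[C-](C(=O)OCC)P(=O)(OCC)OCC)[C@@]2(C)CCCC(C)(C)[C@H]2CC1 | intermediate (not isolated)
41 | ethyl (2E,4E)-2-(2-Dec-ethyl)-5-(tributylstannyl)penta-2,4-dienoate | CC1=C(CC/C(=C\C=C\[Sn](CCCC)(CCCC)CCCC)C(=O)OCC)[C@@]2(C)CCCC(C)(C)[C@H]2CC1 | intermediate
42 | (2E,4E)-2-(2-Dec-ethyl)-5-(tributylstannyl)penta-2,4-dienal | CC1=C(CC/C(=C\C=C\[Sn](CCCC)(CCCC)CCCC)C=O)[C@@]2(C)CCCC(C)(C)[C@H]2CC1 | intermediate (not isolated)
43 | (2E,4E)-2-(2-Dec-ethyl)-5-(tributylstannyl)penta-2,4-dien-1-ol | CC1=C(CC/C(=C\C=C\[Sn](CCCC)(CCCC)CCCC)CO)[C@@]2(C)CCCC(C)(C)[C@H]2CC1 | intermediate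
44 | tetronic acid (furan-2,4(3H,5H)-dione) | O=C1CC(=O)CO1 | starting material
45 | trifluoromethanesulfonic anhydride | O=S(=O)(OS(=O)(=O)C(F)(F)F)C(F)(F)F | starting material
46 | 5-oxo-2,5-dihydrofuran-3-yl trifluoromethanesulfonate | O=C1C=C(OS(=O)(=O)C(F)(F)F)CO1 | intermediate
47 | 4-[(1E,3E)-6-Dec-4-(hydroxymethyl)hexa-1,3-dien-1-yl]furan-2(5H)-one | CC1=C(CC/C(=C\C=C\C2=CC(=O)OC2)CO)[C@@]2(C)CCCC(C)(C)[C@H]2CC1 | target

## Step count and least certain steps

Total step count: 20. Longest linear sequence: 17 steps (steps 1 to 14, 17, 18 and 20); steps 15, 16 and 19 prepare the two coupling partners.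

Step 6 (key step).
- What may go wrong: intermolecular pinacol coupling or simple reduction of the aldehyde, or one-electron reduction of the enone followed by conjugate reduction, may outrun the cyclisation. The reason is that the ketyl must attack a β,β-disubstituted enone carbon and build a quaternary centre next to C5 and near C4. Loss of cis selectivity is less likely, because the tether cannot span the ring.
- Fallback, from 13 back to 16: the ketyl is replaced by a neutral α-silyloxy radical. 13 is treated with PhSeSiMe3 (cat. ZnI2, CH2Cl2) to give the O-silyl hemiselenoacetal (R)-3,5,5-trimethyl-4-[4-(phenylselanyl)-4-(trimethylsilyloxy)butyl]cyclohex-2-en-1-one F1. Slow addition of Bu3SnH and AIBN in benzene at 80 °C abstracts the phenylselanyl group. The C9 radical closes 6-exo onto C10 under the same tether control, and the α-keto radical takes hydrogen from the stannane to give (4aR,8S,8aS)-4,4,8a-trimethyl-8-(trimethylsilyloxy)octahydronaphthalen-2(1H)-one F2. K2CO3 in MeOH removes the silyl group and returns the route to 16. Any C9 epimer formed alongside converges at 19 through steps 7 and 8.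

Step 3.
- What may go wrong: face selection at the enolate carbon may be insufficient, because the gem-dimethyl group next to it is an unusual environment for the ligand pocket. Proton transfer between product and enolate could also erode the configuration or lead to double allylation.
- Fallback, from 3 back to 7: resolution replaces asymmetric catalysis. 3 is deprotonated with LiN(i-Pr)2 and alkylated with allyl bromide to give racemic 6-allyl-3-isobutoxy-5,5-dimethylcyclohex-2-en-1-one F3. Preparative chromatography on a chiral stationary phase delivers 7. The unwanted enantiomer can be racemised with KOt-Bu in t-BuOH and recycled.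

Step 10.
- What may go wrong: deprotonation of the hindered C8 methine or O-sulfonylation of the resulting tetrasubstituted enolate next to the quaternary C10 may be incomplete, and recovered ketone would lower throughput. The same crowding could slow the oxidative addition in step 11.
- Fallback, from 22 back to 27 (it replaces steps 10 and 11): carbonyl addition and dehydration take the place of cross-coupling. CH2=CHMgBr with CeCl3 in THF adds to the C9 carbonyl to give (4aR,8aS)-1-ethenyl-2,5,5,8a-tetramethyldecahydronaphthalen-1-ol F4. Dehydration with Burgess reagent in benzene at 50 °C (or POCl3 in pyridine if the syn geometry is lacking) can only remove the C8 hydrogen, since C10 is quaternary, and gives 27.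

Step 17.
- What may go wrong: geometric control at C13=C14 may be lost to the Z isomer, because α-branched phosphonoacetates equilibrate their adducts less completely than the parent reagent.
- Fallback, from 32 back to 41 (it replaces steps 14 and 17): an α-branched stabilised phosphorane is used, whose olefinations are under stronger thermodynamic control. 32 is heated with Ph3P=CHCO2Et in toluene to give the phosphonium salt (1-ethoxy-1-oxo-4-Dec-butan-2-yl)triphenylphosphonium iodide F5. Aqueous NaOH converts it into the ylide ethyl 4-Dec-2-(triphenylphosphoranylidene)butanoate F6. A Wittig reaction of F6 with 39 in toluene at 90 °C gives 41.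

Step 20.
- What may go wrong: protodestannylation or homocoupling of the electron-rich dienylstannane, hydrolytic decomposition of the vinylogous acyl triflate, and light-induced isomerisation of the triene during isolation.
- Fallback, from 43 back to 47: the polarity of the coupling is reversed. 43 is treated with I2 in CH2Cl2 at 0 °C (iododestannylation with retention) to give (2E,4E)-2-(2-Dec-ethyl)-5-iodopenta-2,4-dien-1-ol F7. 46 is converted with (Bu3Sn)2, Pd(PPh3)4 and LiCl in THF into 4-(tributylstannyl)furan-2(5H)-one F8. Stille coupling of F7 with F8 (Pd2(dba)3, AsPh3, DMF, rt) gives 47.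

## Further compounds

F1 | step 6 | (R)-3,5,5-trimethyl-4-[4-(phenylselanyl)-4-(trimethylsilyloxy)butyl]cyclohex-2-en-1-one (C9 epimers) | C[Si](C)(C)OC([Se]c1ccccc1)CCC[C@H]1C(C)=CC(=O)CC1(C)C
F2 | step 6 | (4aR,8S,8aS)-4,4,8a-trimethyl-8-(trimethylsilyloxy)octahydronaphthalen-2(1H)-one | C[Si](C)(C)O[C@H]1CCC[C@@H]2C(C)(C)CC(=O)C[C@]12C
F3 | step 3 | racemic 6-allyl-3-isobutoxy-5,5-dimethylcyclohex-2-en-1-one | C=CCC1C(=O)C=C(OCC(C)C)CC1(C)C
F4 | step 10 | (4aR,8aS)-1-ethenyl-2,5,5,8a-tetramethyldecahydronaphthalen-1-ol (epimers at C8 and C9) | C=CC1(O)C(C)CC[C@@H]2C(C)(C)CCC[C@]12C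
F5 | step 17 | (1-ethoxy-1-oxo-4-Dec-butan-2-yl)triphenylphosphonium iodide | CC1=C(CCC(C(=O)OCC)[P+](c3ccccc3)(c3ccccc3)c3ccccc3)[C@@]2(C)CCCC(C)(C)[C@H]2CC1.[I-]
F6 | step 17 | ethyl 4-Dec-2-(triphenylphosphoranylidene)butanoate | CC1=C(CCC(C(=O)OCC)=P(c3ccccc3)(c3ccccc3)c3ccccc3)[C@@]2(C)CCCC(C)(C)[C@H]2CC1
F7 | step 20 | (2E,4E)-2-(2-Dec-ethyl)-5-iodopenta-2,4-dien-1-ol | CC1=C(CC/C(=C\C=C\I)CO)[C@@]2(C)CCCC(C)(C)[C@H]2CC1
F8 | step 20 | 4-(tributylstannyl)furan-2(5H)-one | O=C1C=C([Sn](CCCC)(CCCC)CCCC)CO1
A1 | alternative 1 | 6-[2-(tert-butyldimethylsilyloxy)ethyl]-2-ethenyl-1,3,3,5-tetramethylbicyclo[2.2.2]oct-5-en-2-ol (vinyl group on the side of the C5=C6 bridge) | C=C[C@]1(O)C(C)(C)[C@H]2CC[C@]1(C)C(CCO[Si](C)(C)C(C)(C)C)=C2C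
A2 | alternative 1 | cis-decalin C3 ketone with C8=C9 alkene and C9 silyloxyethyl chain | CC1=C(CCO[Si](C)(C)C(C)(C)C)[C@@]2(C)CCC(=O)C(C)(C)[C@H]2CC1
A3 | alternative 2 | methyl (6Z)-7,11-dimethyl-3-oxododeca-6,10-dienoate | COC(=O)CC(=O)CC/C=C(C)\CCC=C(C)C
A4 | alternative 2 | cis-fused bicyclic β-keto ester (C8 enol form) | OC1=C(C(=O)OC)[C@@]2(C)CCCC(C)(C)[C@H]2CC1
A5 | alternative 3 | 2,6-dimethyl-1,4-benzoquinone | CC1=CC(=O)C=C(C)C1=O
A6 | alternative 3 | 4-methylpenta-1,3-diene | C=CC=C(C)C
A7 | alternative 3 | cis-fused Diels–Alder adduct (carbonyls at C6 and C9) | O=C1C(C)=CC(=O)[C@H]2[C@]1(C)CC=CC2(C)C
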